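## Retrosynthetic overview

1. The furanone is the only ring made. It is opened at C2–C3 to a phenyl enol carbonate of a cross-conjugated dienone; hydride addition to the vinyl ketone gives the C3 enolate, which closes the ring on the carbonate carbon (reductive Claisen) in the last step.
2. Enabling feature: in the furanone, C5 carries the ring oxygen O1 and is alpha to the C4 carbonyl. O1–C2(=O) can therefore be stored as a carbonate on the (5E)-enol of a 4,5-diketone, with C3 and its methyl latent in a vinyl group on C4.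
3. (E)-C5=C6: E(O)-selective enolisation of an alkynyl ketone (slim alkyne on C5) and O-acylation with ClCO2Ph; the alkyne is then turned into the vinyl ketone by Meyer–Schuster rearrangement.
4. Chain: C12–C13 by Zr-catalysed carboalumination and Pd-catalysed allylation (skipped E,E-diene); C7 from (S)-citronellal; the furyl ketone part from geranyl acetate and 3-bromofuran.
5. Ring order: the furan is bought in; the furanone is closed last.

Key step: step 15

Remark (numbering and assumption): target atoms are O1, C2 (lactone C=O), C3 (C–CH3), C4 (C–OH), C5, then C6 (=CH), C7 (stereocentre) to C18 (furyl ketone). The SMILES places C7 cis to C4 across C5=C6, so the route is built for the (5E) isomer with (S)-C7. The carbinol centres at C5 (steps 1–9) and C18 (steps 7–13) are carried as mixtures and removed by oxidation.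

## Route

Step 1
Reactants: 1 (S)-citronellal; 2 tert-butyldimethyl(prop-2-yn-1-yloxy)silane
Product: 4 (4RS,6S)-1-[(tert-butyldimethylsilyl)oxy]-6,10-dimethylundec-9-en-2-yn-4-ol, via lithium acetylide 3 (not isolated)
Conditions: n-BuLi, THF, −78 °C; then 1, −78 → 0 °C; H2O
Reagents that add atoms: none
Why: Addition of a lithium acetylide to an aldehyde; the new carbinol centre is a mixture that is removed in step 10, and the citronellal centre (future C7, beta to the carbonyl) cannot epimerise.

Step 2
Reactants: 4
Product: 6 (4S,6RS)-9-[(tert-butyldimethylsilyl)oxy]-4-methylnon-7-yne-1,6-diol, via aldehyde 5 (not isolated)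
Conditions: O3, CH2Cl2/MeOH, −78 °C (Sudan Red 7B end point); then NaBH4 (excess), −78 °C → rt
Reagents that add atoms: ozone, [O-][O+]=O
Why: Ozonolysis with reductive work-up; the electron-rich trisubstituted alkene reacts far faster than the internal alkyne, and borohydride reduces the cleavage product in the same flask to the primary alcohol.

Step 3
Reactants: 6
Product: 7 (4RS,6S)-1-[(tert-butyldimethylsilyl)oxy]-9-iodo-6-methylnon-2-yn-4-ol
Conditions: I2, PPh3, imidazole, CH2Cl2, 0 °C
Reagents that add atoms: iodine, II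
Why: Appel-type iodination, which should select the unhindered primary alcohol over the secondary propargylic one.

Step 4
Reactants: 7
Product: 8 (4RS,6S)-1-[(tert-butyldimethylsilyl)oxy]-6-methylundeca-2,10-diyn-4-ol
Conditions: LiC≡CH·H2NCH2CH2NH2 (3 equiv), DMSO, 10 °C → rt; aq NH4Cl
Reagents that add atoms: lithium acetylide ethylenediamine complex, [Li]C#C.NCCN
Why: SN2 alkylation of lithium acetylide by a primary iodide; excess reagent deprotonates the free hydroxyl, and the alkoxide is a spectator.

Step 5
Reactants: 9 geranyl acetate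
Product: 10 (2E)-5-(3,3-dimethyloxiran-2-yl)-3-methylpent-2-en-1-yl acetate (racemic)
Conditions: mCPBA (1.0 equiv), CH2Cl2, 0 °C
Reagents that add atoms: mCPBA, OOC(=O)c1cccc(Cl)c1
Why: Prilezhaev epoxidation, selective for the more electron-rich 6,7-alkene over the alkene deactivated by the allylic acetate.

Step 6
Reactants: 10
Product: 11 (2E)-3-methyl-6-oxohex-2-en-1-yl acetate
Conditions: H5IO6, THF/Et2O, 0 °C
Reagents that add atoms: none
Why: Periodic acid opens the epoxide and cleaves the resulting glycol to the aldehyde and acetone in one operation, leaving the (E)-allylic acetate untouched.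

Step 7
Reactants: 12 3-bromofuran; 11
Product: 14 (2E,6RS)-6-(furan-3-yl)-6-hydroxy-3-methylhex-2-en-1-yl acetate, via furan-3-yllithium 13 (not isolated)
Conditions: n-BuLi, THF, −78 °C; then 11, −78 °C; H2O
Reagents that add atoms: none
Why: Bromine–lithium exchange and 1,2-addition; at −78 °C 3-furyllithium keeps its position and the aldehyde is attacked much faster than the acetate.

Step 8
Reactants: 14
Product: 15 (2E,6RS)-6-[(tert-butyldimethylsilyl)oxy]-6-(furan-3-yl)-3-methylhex-2-en-1-yl acetate
Conditions: TBSCl, imidazole, DMF, rt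
Reagents that add atoms: tert-butyldimethylsilyl chloride, CC(C)(C)[Si](C)(C)Cl
Why: Imidazole-promoted silylation of the secondary alcohol, so that this part carries no acidic or enolisable group in the amide-base step 11.

Step 9
Reactants: 8; 15
Product: 17 (4RS,6S,10E,13E,17RS)-1,17-bis[(tert-butyldimethylsilyl)oxy]-17-(furan-3-yl)-6,10,14-trimethylheptadeca-10,13-dien-2-yn-4-ol, via alkenylalane 16 (not isolated)
Conditions: Me3Al (3.5 equiv), Cp2ZrCl2 (0.25 equiv), CH2Cl2, 0 °C → rt; then 15, Pd(PPh3)4 (5 mol%), THF, rt; H2O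
Reagents that add atoms: trimethylaluminium, C[Al](C)C
Why: Negishi zirconium-catalysed syn-carboalumination puts methyl on the internal and aluminium on the terminal carbon of the terminal alkyne only, which sets (E)-C11=C12. Coupling of the alkenylalane with the allylic acetate under zerovalent palladium at the primary terminus, with retention at both alkenes, should then give the skipped (E,E)-diene.

Step 10
Reactants: 17
Product: 18 (6S,10E,13E,17RS)-1,17-bis[(tert-butyldimethylsilyl)oxy]-17-(furan-3-yl)-6,10,14-trimethylheptadeca-10,13-dien-2-yn-4-one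
Conditions: Dess–Martin periodinane, CH2Cl2, 0 °C → rt
Reagents that add atoms: none
Why: Dess–Martin oxidation of the propargylic alcohol to the ynone; silyl ethers, furan and the diene are inert, and the carbinol mixture is removed.

Step 11
Reactants: 18
Product: 20 (4E,6S,10E,13E,17RS)-1,17-bis[(tert-butyldimethylsilyl)oxy]-17-(furan-3-yl)-6,10,14-trimethylheptadeca-4,10,13-trien-2-yn-4-yl phenyl carbonate, via lithium enolate 19 (not isolated)
Conditions: LDA (1.1 equiv), THF, −78 °C; then DMPU, ClCO2Ph, −78 → −40 °C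
Reagents that add atoms: phenyl chloroformate, O=C(Cl)Oc1ccccc1
Why: Kinetic enolisation by the Ireland model: the slim alkynyl group on the carbonyl carbon causes no allylic strain, so the E(O)-enolate (C7 chain trans to O, cis to the alkyne) should predominate. O-acylation by the chloroformate in the presence of DMPU fixes this as the (E)-enol carbonate, which is the geometry of C5=C6 in the target; C7 is beta to the carbonyl and is not touched.

Step 12
Reactants: 20
Product: 21 (4E,6S,10E,13E,17RS)-17-(furan-3-yl)-1,17-dihydroxy-6,10,14-trimethylheptadeca-4,10,13-trien-2-yn-4-yl phenyl carbonate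
Conditions: HF·pyridine, pyridine, THF, 0 °C → rt
Reagents that add atoms: none
Why: Buffered fluoride cleavage of both silyl ethers; the phenyl enol carbonate is sensitive to base and nucleophiles but should tolerate these mildly acidic conditions.

Step 13
Reactants: 21
Product: 22 (4E,6S,10E,13E,17RS)-17-(furan-3-yl)-17-hydroxy-6,10,14-trimethyl-3-oxoheptadeca-1,4,10,13-tetraen-4-yl phenyl carbonate
Conditions: Ph3PAuNTf2 (2 mol%), 4-MeOC6H4B(OH)2 (0.2 equiv), toluene, rt
Reagents that add atoms: none
Why: Meyer–Schuster rearrangement of a primary propargylic alcohol under monovalent gold: oxygen is delivered to the alkyne carbon remote from the carbinol (C4) and the hydroxyl leaves, so the ketone lands regiospecifically on C4 and the former CH2OH becomes the vinyl terminus. Attack from the enol carbonate carbonyl is blocked because it would place gold on the inner face next to C7, so the (E)-enol carbonate is kept.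

Step 14
Reactants: 22
Product: 23 (4E,6S,10E,13E)-17-(furan-3-yl)-6,10,14-trimethyl-3,17-dioxoheptadeca-1,4,10,13-tetraen-4-yl phenyl carbonate
Conditions: Dess–Martin periodinane, CH2Cl2, 0 °C
Reagents that add atoms: none
Why: Dess–Martin oxidation of the furyl carbinol under neutral conditions; no base or nucleophile is present that could isomerise the (E)-enol carbonate or add to the vinyl ketone.

Step 15
Reactants: 23
Product: 25 (5E)-5-[(2S,6E,9E)-13-(furan-3-yl)-2,6,10-trimethyl-13-oxotrideca-6,9-dien-1-ylidene]-4-hydroxy-3-methylfuran-2(5H)-one, via copper enolate 24 (not isolated)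
Conditions: [(Ph3P)CuH]6 (0.25 equiv of hexamer), toluene/THF, −40 → 0 °C; then 1 M HCl
Reagents that add atoms: none
Why: Proposed new method: Monovalent copper hydride adds hydride to the unsubstituted vinyl terminus of the dienone, which gives copper enolate 24 with its nucleophilic carbon at C3 and turns the vinyl CH2 into the C3 methyl; C3 then attacks the carbonate carbon C2 held on the enol oxygen O1, and loss of phenoxide and enolisation of the 2,4-dione give the tetronic acid. The closest known reaction types are the reductive aldol cyclisation of enones with Stryker's reagent and the intramolecular Claisen (Baker–Venkataraman-type) acylation of ketone enolates by aryl carbonates that leads to 4-hydroxycoumarins. The furanone closes through C2–C3 by a 5-exo-trig attack on the carbonyl with the enolate double bond inside the new ring (5-enolendo-exo-trig, the mode of the Dieckmann route to tetronic acids). No stereocentre is formed (C3 becomes sp2); (S)-C7 and (E)-C5=C6 are kept because O1 stays acylated until the ring is closed and no free base is present to remove the gamma hydrogen at C7. The step needs hydride delivery to the vinyl ketone and not to the hindered alpha-oxygenated enone or the furyl ketone, which the unhindered CH2 terminus and the inertness of this hydride towards isolated ketones should secure. It also needs C- over O-acylation, which is favoured because O-attack would give a strained bis-alkylidene cyclic carbonate that can revert, whereas C-attack ends in the stable tetronate.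

## Compound list

1 | (S)-citronellal, (3S)-3,7-dimethyloct-6-enal | O=CC[C@@H](C)CCC=C(C)C | starting material
2 | tert-butyldimethyl(prop-2-yn-1-yloxy)silane | C#CCO[Si](C)(C)C(C)(C)C | starting material
3 | {3-[(tert-butyldimethylsilyl)oxy]prop-1-yn-1-yl}lithium | [Li]C#CCO[Si](C)(C)C(C)(C)C | intermediate (not isolated)
4 | (4RS,6S)-1-[(tert-butyldimethylsilyl)oxy]-6,10-dimethylundec-9-en-2-yn-4-ol | CC(C)(C)[Si](C)(C)OCC#CC(O)C[C@@H](C)CCC=C(C)C | intermediate
5 | (4S,6RS)-9-[(tert-butyldimethylsilyl)oxy]-6-hydroxy-4-methylnon-7-ynal | CC(C)(C)[Si](C)(C)OCC#CC(O)C[C@@H](C)CCC=O | intermediate (not isolated)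
6 | (4S,6RS)-9-[(tert-butyldimethylsilyl)oxy]-4-methylnon-7-yne-1,6-diol | CC(C)(C)[Si](C)(C)OCC#CC(O)C[C@@H](C)CCCO | intermediate
7 | (4RS,6S)-1-[(tert-butyldimethylsilyl)oxy]-9-iodo-6-methylnon-2-yn-4-ol | CC(C)(C)[Si](C)(C)OCC#CC(O)C[C@@H](C)CCCI | intermediate
8 | (4RS,6S)-1-[(tert-butyldimethylsilyl)oxy]-6-methylundeca-2,10-diyn-4-ol | CC(C)(C)[Si](C)(C)OCC#CC(O)C[C@@H](C)CCCC#C | intermediate
9 | geranyl acetate, (2E)-3,7-dimethylocta-2,6-dien-1-yl acetate | CC(=O)OC/C=C(\C)CCC=C(C)C | starting material
10 | (2E)-5-(3,3-dimethyloxiran-2-yl)-3-methylpent-2-en-1-yl acetate (racemic) | CC(=O)OC/C=C(\C)CCC1OC1(C)C | intermediate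
11 | (2E)-3-methyl-6-oxohex-2-en-1-yl acetate | CC(=O)OC/C=C(\C)CCC=O | intermediate
12 | 3-bromofuran | Brc1ccoc1 | starting material
13 | furan-3-yllithium | [Li]c1ccoc1 | intermediate (not isolated)
14 | (2E,6RS)-6-(furan-3-yl)-6-hydroxy-3-methylhex-2-en-1-yl acetate | CC(=O)OC/C=C(\C)CCC(O)c1ccoc1 | intermediate
15 | (2E,6RS)-6-[(tert-butyldimethylsilyl)oxy]-6-(furan-3-yl)-3-methylhex-2-en-1-yl acetate | CC(=O)OC/C=C(\C)CCC(O[Si](C)(C)C(C)(C)C)c1ccoc1 | intermediate
16 | (E)-alkenyl(dimethyl)alane from 8, with the C4 oxygen as its dimethylaluminium alkoxide | CC(C)(C)[Si](C)(C)OCC#CC(O[Al](C)C)C[C@@H](C)CCC/C(C)=C/[Al](C)C | intermediate (not isolated)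
17 | (4RS,6S,10E,13E,17RS)-1,17-bis[(tert-butyldimethylsilyl)oxy]-17-(furan-3-yl)-6,10,14-trimethylheptadeca-10,13-dien-2-yn-4-ol | CC(C)(C)[Si](C)(C)OCC#CC(O)C[C@@H](C)CCC/C(C)=C/C/C=C(\C)CCC(O[Si](C)(C)C(C)(C)C)c1ccoc1 | intermediate
18 | (6S,10E,13E,17RS)-1,17-bis[(tert-butyldimethylsilyl)oxy]-17-(furan-3-yl)-6,10,14-trimethylheptadeca-10,13-dien-2-yn-4-one | CC(C)(C)[Si](C)(C)OCC#CC(=O)C[C@@H](C)CCC/C(C)=C/C/C=C(\C)CCC(O[Si](C)(C)C(C)(C)C)c1ccoc1 | intermediate
19 | lithium (4E)-enolate of 18 (O–Li on C4, C6 chain cis to the alkyne) | CC(C)(C)[Si](C)(C)OCC#C/C(O[Li])=C\[C@@H](C)CCC/C(C)=C/C/C=C(\C)CCC(O[Si](C)(C)C(C)(C)C)c1ccoc1 | intermediate (not isolated)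
20 | (4E,6S,10E,13E,17RS)-1,17-bis[(tert-butyldimethylsilyl)oxy]-17-(furan-3-yl)-6,10,14-trimethylheptadeca-4,10,13-trien-2-yn-4-yl phenyl carbonate | CC(C)(C)[Si](C)(C)OCC#C/C(OC(=O)Oc1ccccc1)=C\[C@@H](C)CCC/C(C)=C/C/C=C(\C)CCC(O[Si](C)(C)C(C)(C)C)c1ccoc1 | intermediate
21 | (4E,6S,10E,13E,17RS)-17-(furan-3-yl)-1,17-dihydroxy-6,10,14-trimethylheptadeca-4,10,13-trien-2-yn-4-yl phenyl carbonate | OCC#C/C(OC(=O)Oc1ccccc1)=C\[C@@H](C)CCC/C(C)=C/C/C=C(\C)CCC(O)c1ccoc1 | intermediate
22 | (4E,6S,10E,13E,17RS)-17-(furan-3-yl)-17-hydroxy-6,10,14-trimethyl-3-oxoheptadeca-1,4,10,13-tetraen-4-yl phenyl carbonate | C=CC(=O)/C(OC(=O)Oc1ccccc1)=C\[C@@H](C)CCC/C(C)=C/C/C=C(\C)CCC(O)c1ccoc1 | intermediate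
23 | (4E,6S,10E,13E)-17-(furan-3-yl)-6,10,14-trimethyl-3,17-dioxoheptadeca-1,4,10,13-tetraen-4-yl phenyl carbonate | C=CC(=O)/C(OC(=O)Oc1ccccc1)=C\[C@@H](C)CCC/C(C)=C/C/C=C(\C)CCC(=O)c1ccoc1 | intermediate
24 | copper enolate from 23 (O–Cu on C3, nucleophilic carbon C2 of the heptadecane chain, phosphine-ligated) | CC=C(O[Cu])/C(OC(=O)Oc1ccccc1)=C\[C@@H](C)CCC/C(C)=C/C/C=C(\C)CCC(=O)c1ccoc1 | intermediate (not isolated)
25 | (5E)-5-[(2S,6E,9E)-13-(furan-3-yl)-2,6,10-trimethyl-13-oxotrideca-6,9-dien-1-ylidene]-4-hydroxy-3-methylfuran-2(5H)-one | CC1=C(O)/C(=C\[C@@H](C)CCC/C(C)=C/C/C=C(\C)CCC(=O)c2ccoc2)OC1=O | target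

## Step count and risks

Total step count: 15. Longest linear sequence: 11 steps (steps 1–4 and 9–15; the branch through steps 5–8 and 9–15 is equally long).

Steps most likely to fail:

1. Step 15 (proposed new method). The copper enolate may be protonated or acylated on oxygen faster than it closes the ring at carbon, or hydride may also reach the second enone. Fallback with known chemistry, from 23: the vinyl group is hydrogenated with H2 and RhCl(PPh3)3 in toluene to the ethyl ketone (4E,6S,10E,13E)-17-(furan-3-yl)-6,10,14-trimethyl-3,17-dioxoheptadeca-4,10,13-trien-4-yl phenyl carbonate F1. This is cyclised by kinetic deprotonation with LiN(SiMe3)2 (3 equiv, THF, −78 → −20 °C, then 1 M HCl; the furyl ketone is carried as a spectator enolate) in a Claisen (Baker–Venkataraman-type) acylation by the aryl carbonate, and the route is rejoined at 25.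

2. Step 13. Ionisation or etherification of the unprotected furyl carbinol and conjugate addition to the newly formed vinyl ketone may compete with the 1,3-transposition. Fallback, from 20: only the primary silyl ether is cleaved (HF·pyridine, pyridine, THF, 0 °C, short time) to the mono-silylated propargylic alcohol (4E,6S,10E,13E,17RS)-17-[(tert-butyldimethylsilyl)oxy]-17-(furan-3-yl)-1-hydroxy-6,10,14-trimethylheptadeca-4,10,13-trien-2-yn-4-yl phenyl carbonate F2. The Meyer–Schuster rearrangement is run on this protected substrate (Ph3PAuNTf2 with the boronic acid, or MoO2(acac)2/Ph3PAuCl/AgOTf in toluene) to the silylated dienone (4E,6S,10E,13E,17RS)-17-[(tert-butyldimethylsilyl)oxy]-17-(furan-3-yl)-6,10,14-trimethyl-3-oxoheptadeca-1,4,10,13-tetraen-4-yl phenyl carbonate F3. HF·pyridine then removes the remaining silyl ether and the route is rejoined at 22.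

3. Step 11. The enolisation may not be E(O)-selective enough, or the enolate may be acylated at carbon instead of oxygen. Fallback, from 18: enolisation in the presence of Me3SiCl (LDA, THF, −78 °C, internal quench) gives the trimethylsilyl enol ether (4E,6S,10E,13E,17RS)-1,17-bis[(tert-butyldimethylsilyl)oxy]-17-(furan-3-yl)-6,10,14-trimethyl-4-[(trimethylsilyl)oxy]heptadeca-4,10,13-trien-2-yne F4, which can be purified and its geometry checked. MeLi (THF, 0 °C) then releases the amine-free lithium enolate 19 with retention of geometry, and ClCO2Ph/DMPU gives 20.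

Further compounds
F1 | step 15 | (4E,6S,10E,13E)-17-(furan-3-yl)-6,10,14-trimethyl-3,17-dioxoheptadeca-4,10,13-trien-4-yl phenyl carbonate | CCC(=O)/C(OC(=O)Oc1ccccc1)=C\[C@@H](C)CCC/C(C)=C/C/C=C(\C)CCC(=O)c1ccoc1
F2 | step 13 | (4E,6S,10E,13E,17RS)-17-[(tert-butyldimethylsilyl)oxy]-17-(furan-3-yl)-1-hydroxy-6,10,14-trimethylheptadeca-4,10,13-trien-2-yn-4-yl phenyl carbonate | OCC#C/C(OC(=O)Oc1ccccc1)=C\[C@@H](C)CCC/C(C)=C/C/C=C(\C)CCC(O[Si](C)(C)C(C)(C)C)c1ccoc1
F3 | step 13 | (4E,6S,10E,13E,17RS)-17-[(tert-butyldimethylsilyl)oxy]-17-(furan-3-yl)-6,10,14-trimethyl-3-oxoheptadeca-1,4,10,13-tetraen-4-yl phenyl carbonate | C=CC(=O)/C(OC(=O)Oc1ccccc1)=C\[C@@H](C)CCC/C(C)=C/C/C=C(\C)CCC(O[Si](C)(C)C(C)(C)C)c1ccoc1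
F4 | step 11 | (4E,6S,10E,13E,17RS)-1,17-bis[(tert-butyldimethylsilyl)oxy]-17-(furan-3-yl)-6,10,14-trimethyl-4-[(trimethylsilyl)oxy]heptadeca-4,10,13-trien-2-yne | CC(C)(C)[Si](C)(C)OCC#C/C(O[Si](C)(C)C)=C\[C@@H](C)CCC/C(C)=C/C/C=C(\C)CCC(O[Si](C)(C)C(C)(C)C)c1ccoc1
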